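The runs were computed for an exercise, noise included.

Before I charge this flask, I want one figure: what a converted substrate costs in reagent.

all flasks: substrate 1.5 M

| flask | reagent | remark | time |
|---|---|---|---|
| west | 1.5 M | run made earlier |  |
| east | 2.2 M | run made earlier |  |
| flask | 3.00 M |  | 2.5 min |

| run | time / s | other mono adduct / % | mono adduct / % | substrate / % |
|---|---|---|---|---|
| west | 15.0 | 23 | 8 | 63 |
| west | 40.0 | 41 | 5 | 38 |
| west | 80.0 | 41 | 5 | 31 |
| west | 120 | 43 | 7 | 25 |
| east | 15.0 | 34 | 6 | 43 |
| east | 40.0 | 44 | 10 | 22 |
| east | 80.0 | 49 | 2 | 12 |
| east | 120 | 54 | 2 | 7 |

(standard deviation of a reading: 2 percentage points)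
- equivalents of reagent to substrate, everything else as given, that leave most other mono adduct at 2.5 min
- the amount of other mono adduct then, in percent of the substrate charged
- the amount of other mono adduct with the amounts as given

The columns do not close. I take the shortfall as double product, which holds two reagent. From the last east reading,

w = 1 + double product / substrate converted = 1.40

This w is the reagent cost, reagent used per substrate converted.

For the rate constant k of substrate loss, the first east reading with reagent held at its charge gives 0.0256 M⁻¹ s⁻¹. Going round again with the mean of the charge and the 1.09 M then left gives

k = 0.0342 M⁻¹ s⁻¹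

I reckon two extreme versions of the flask, with c the charges and t the time:

reagent stays at its charge: k·c(reagent)·t = 15.4
reagent stands from the start at the level R that w leaves at the end: R = c(reagent) − w·c(substrate) = 0.903 M, so k·R·t = 4.63

I expect the real exposure between these two, so I expect about 0.975% of the substrate or less to be left in the flask. I also expect reagent near R and other mono adduct of about 60.0% or somewhat less. I look for the best charge between w and the flask's 2.00 equivalents.

The forecast says 1.65 equiv, 54% and 50%: “The maximum is flat.” The flask gives 1.63 equiv, 55.4% and 53.4%.

    substrate + reagent → mono adduct (k = 0.0120 M⁻¹ s⁻¹)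
    substrate + reagent → other mono adduct (k = 0.0200 M⁻¹ s⁻¹)
    reagent + mono adduct → double product (k = 0.0760 M⁻¹ s⁻¹)
    reagent + other mono adduct → double product (k = 0.00110 M⁻¹ s⁻¹)

In the flask, the step from substrate to other mono adduct has half of its turnover up to 2.5 min behind it by 0.144 min and 97% by 1.25 min, when other mono adduct stands at 55.4%. By 2.50 min other mono adduct is down to 53.4%, made at 0.149 of the rate it is used up, with 0.816 M of reagent left.

A neighbour flask is charged like this one but with 1.2 M of reagent. If its reagent is used up, w leaves 42.8% of its substrate, and going round with the cost from the last west reading, 1.33, leaves 40.0%. At 2.50 min the neighbour flask holds 37% of its substrate and 0.87% of its reagent.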